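**Plan**
- Retrosynthesis cuts the two C2–CH2 bonds of the bridge (formaldehyde plus two identical halves), then in each half C1–C2 and C3–C4 of ring B, then the aryl–acetyl bond, and last the two bonds of a four-membered ring fused to ring A.
- Enabling feature: numbered as a naphthalen-1(4H)-one, each half has its C1 ketone on C8a and its gem-dimethyl C4 on the adjacent C4a. These are the ketene and isopropylidene termini of the o-quinoid vinylketene released by an 8,8-dimethylbenzocyclobutenone, and C2–C3(O) maps onto an ynol ether.
- Forward: ring A is bought as 1; an aryne [2+2] fuses the cyclobutenone ketal; ortho-lithiation brings in the acetyl group; light opens the four-membered ring and ethoxyacetylene closes ring B; hydrolysis and demethylation follow; formaldehyde joins two halves.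
- Stereochemistry: the target has no stereocentre (C4 is gem-dimethyl, the bridge is CH2), so only regiochemistry has to be controlled.

Key step: step 3

Remark: the target is an achiral bis(1,3-dione) drawn as one enol tautomer, and all tautomers of 12, 13 and 16 are treated as the same compounds; 2 and the hexanes solution of 9 are taken as purchasable.

**Route**

Step 1
Reactants: 1 1-bromo-3,5-dimethoxybenzene; 2 1,1-dimethoxy-2-methylprop-1-ene
Product: 4 3,5,7,7-tetramethoxy-8,8-dimethylbicyclo[4.2.0]octa-1,3,5-triene, via 3,5-dimethoxybenzyne 3 (not isolated)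
Conditions: NaNH2 (3 equiv), 2 (3 equiv), THF, reflux
Reagents that add atoms: none
Why: Aryne [2+2] cycloaddition with a ketene acetal: NaNH2 removes the ring hydrogen between bromine and a methoxy group, loss of bromide gives 3, and the nucleophilic CMe2 terminus of 2 attacks the aryne carbon remote from the flanking methoxy group so that the aryl anion beside that methoxy group closes onto the dimethoxycarbenium carbon, which places the ketal carbon next to C–OMe and the gem-dimethyl carbon next to C–H, as ring B later requires.

Step 2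
Reactants: 4 3,5,7,7-tetramethoxy-8,8-dimethylbicyclo[4.2.0]octa-1,3,5-triene; 5 N-methoxy-N-methylacetamide
Product: 8 4-acetyl-3,5-dimethoxy-8,8-dimethylbicyclo[4.2.0]octa-1,3,5-trien-7-one, via 4-lithio ketal 6 (not isolated), via 4-acetyl ketal 7 (not isolated)
Conditions: n-BuLi, THF, 0 °C; then 5, −78 °C → rt; then 2 M aq. HCl, rt
Reagents that add atoms: water, O
Why: Directed ortho-metalation at the only position flanked by two methoxy groups followed by Weinreb ketone synthesis installs the acetyl group without over-addition, and the dilute acid then hydrolyses the strained dimethyl ketal, whose oxocarbenium ion is stabilised by the ortho and para methoxy groups, while the hindered aryl ketone is inert.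

Step 3
Reactants: 8 4-acetyl-3,5-dimethoxy-8,8-dimethylbicyclo[4.2.0]octa-1,3,5-trien-7-one; 9 ethoxyacetylene
Product: 11 7-acetyl-3-ethoxy-6,8-dimethoxy-4,4-dimethylnaphthalen-1(4H)-one, via o-quinoid vinylketene 10 (not isolated)
Conditions: hν (350 nm, Pyrex), 9 (20 equiv, hexanes solution), dry degassed toluene, 0 °C
Reagents that add atoms: none
Why: Proposed new method: light opens the four-membered ring of 8 in the known way to the o-quinoid vinylketene 10, whose ketene carbon (future C1) sits on C8a and whose isopropylidene carbon (future C4) sits on C4a, and the ynol ether is expected to add across these two termini; the closest known reactions are the trapping of photochemically or thermally generated benzocyclobutenone ketene methides by nucleophiles and dienophiles and the ketene–ynol ether union of the Danheiser benzannulation. The nucleophilic CH terminus of 9 should attack the electrophilic ketene carbon to form C1–C2, and the oxygen-stabilised cationic carbon should then be captured by C4 of the dienolate to form C3–C4, so ring B closes as a formal [4+2] cycloaddition (six-membered ring from the four-atom vinylketene and the two alkyne carbons), concerted or stepwise through a zwitterion. No stereocentre is formed, since C4 carries two methyl groups. The regiochemistry (ethoxy at C3, not C2) follows from the matched polarity of ketene carbon and ynol ether, and closure at C4 rather than at C8a (the [2+2] mode of simple vinylketenes) is favoured because only it restores the aromaticity of ring A. Capture must outrun the [1,5]-hydrogen shift from a C4 methyl group to the ketene carbon; this is addressed by generating 10 with light at 0 °C in a large excess of 9, where untrapped 10 can reclose to 8 and the ynol ether does not fragment thermally.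

Step 4
Reactants: 11 7-acetyl-3-ethoxy-6,8-dimethoxy-4,4-dimethylnaphthalen-1(4H)-one
Product: 12 7-acetyl-3-hydroxy-6,8-dimethoxy-4,4-dimethylnaphthalen-1(4H)-one
Conditions: 2 M aq. HCl, THF, 50 °C
Reagents that add atoms: water, O
Why: Acid-catalysed hydrolysis of a vinylogous ester (protonation at C2, addition of water at C3, loss of ethanol) should give the cyclic 1,3-dione as its enol, while the aryl methyl ethers and the acetyl group are stable to dilute acid.

Step 5
Reactants: 12 7-acetyl-3-hydroxy-6,8-dimethoxy-4,4-dimethylnaphthalen-1(4H)-one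
Product: 13 7-acetyl-3,6,8-trihydroxy-4,4-dimethylnaphthalen-1(4H)-one
Conditions: BBr3 (6 equiv), CH2Cl2, −78 °C → rt; then H2O
Reagents that add atoms: none
Why: Lewis-acid cleavage of aryl methyl ethers by BBr3 is assisted here by chelation, since each methoxy group is ortho to a carbonyl group (C8–OMe to C1=O and the acetyl group, C6–OMe to the acetyl group), and the enolised dione is held as a boron chelate until hydrolysis.

Step 6
Reactants: 13 7-acetyl-3,6,8-trihydroxy-4,4-dimethylnaphthalen-1(4H)-one (two molecules); 14 formaldehyde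
Product: 16 2,2'-methylenebis[7-acetyl-3,6,8-trihydroxy-4,4-dimethylnaphthalen-1(4H)-one], via 2-methylidene dione 15 (not isolated)
Conditions: 37% aq. CH2O (0.5 equiv), NaOAc (cat.), EtOH/H2O, rt
Reagents that add atoms: none
Why: Knoevenagel condensation of formaldehyde at the acidic C2 of the cyclic 1,3-dione gives 15, which should take up a second molecule of 13 by Michael addition as in the formaldehyde–dimedone reaction, while the only free ring-A position, C5, is deactivated by two acyl groups and shielded by the peri gem-dimethyl group.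

**Compound list**

1 | 1-bromo-3,5-dimethoxybenzene | COc1cc(Br)cc(OC)c1 | starting material
2 | 1,1-dimethoxy-2-methylprop-1-ene | COC(OC)=C(C)C | starting material
3 | 3,5-dimethoxybenzyne (1,2-didehydro-3,5-dimethoxybenzene) | COC1=CC(OC)=CC#C1 | intermediate
4 | 3,5,7,7-tetramethoxy-8,8-dimethylbicyclo[4.2.0]octa-1,3,5-triene | COc1cc(OC)c2c(c1)C(C)(C)C2(OC)OC | intermediate
5 | N-methoxy-N-methylacetamide | CC(=O)N(C)OC | starting material
6 | (3,5,7,7-tetramethoxy-8,8-dimethylbicyclo[4.2.0]octa-1,3,5-trien-4-yl)lithium | [Li]c1c(OC)cc2c(c1OC)C(OC)(OC)C2(C)C | intermediate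
7 | 1-(3,5,7,7-tetramethoxy-8,8-dimethylbicyclo[4.2.0]octa-1,3,5-trien-4-yl)ethan-1-one | CC(=O)c1c(OC)cc2c(c1OC)C(OC)(OC)C2(C)C | intermediate
8 | 4-acetyl-3,5-dimethoxy-8,8-dimethylbicyclo[4.2.0]octa-1,3,5-trien-7-one | CC(=O)c1c(OC)cc2c(c1OC)C(=O)C2(C)C | intermediate
9 | ethoxyacetylene (ethoxyethyne) | CCOC#C | starting material
10 | 1-[2,6-dimethoxy-3-(oxomethylidene)-4-(propan-2-ylidene)cyclohexa-1,5-dien-1-yl]ethan-1-one | CC(=O)C1=C(OC)C(=C=O)C(=C(C)C)C=C1OC | intermediate
11 | 7-acetyl-3-ethoxy-6,8-dimethoxy-4,4-dimethylnaphthalen-1(4H)-one | CCOC1=CC(=O)c2c(OC)c(C(C)=O)c(OC)cc2C1(C)C | intermediate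
12 | 7-acetyl-3-hydroxy-6,8-dimethoxy-4,4-dimethylnaphthalen-1(4H)-one | CC(=O)c1c(OC)cc2c(c1OC)C(=O)C=C(O)C2(C)C | intermediate
13 | 7-acetyl-3,6,8-trihydroxy-4,4-dimethylnaphthalen-1(4H)-one | CC(=O)c1c(O)cc2c(c1O)C(=O)C=C(O)C2(C)C | intermediate
14 | formaldehyde | C=O | starting material
15 | 7-acetyl-6,8-dihydroxy-4,4-dimethyl-2-methylidenenaphthalene-1,3(2H,4H)-dione | CC(=O)c1c(O)cc2c(c1O)C(=O)C(=C)C(=O)C2(C)C | intermediate
16 | 2,2'-methylenebis[7-acetyl-3,6,8-trihydroxy-4,4-dimethylnaphthalen-1(4H)-one] | CC(=O)c1c(O)cc2c(c1O)C(=O)C(CC1=C(O)C(C)(C)c3cc(O)c(C(C)=O)c(O)c3C1=O)=C(O)C2(C)C | target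

**Step count**

Total: 6 steps. Longest linear sequence: 6 steps (1 → 4 → 8 → 11 → 12 → 13 → 16; both halves are the same intermediate 13).

**Steps most likely to fail**

Step 3 (bears the label). The [1,5]-hydrogen shift from a methyl group on the isopropylidene carbon to the ketene carbon of 10 may outpace bimolecular capture and drain the ketene irreversibly. Prolonged irradiation may also trigger secondary photoreactions of the aryl ketone chromophores. The fallback uses known chemistry, sets out from 1 and rejoins the route at 12; ring B is closed by an intramolecular Friedel–Crafts acylation of a β-keto ester instead of a cycloaddition.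
- Lithiation of 1 between the methoxy groups with LiN(i-Pr)2 (THF, −78 °C) should give (4-bromo-2,6-dimethoxyphenyl)lithium F1.
- Acylation of this species by 5 gives 1-(4-bromo-2,6-dimethoxyphenyl)ethan-1-one F2.
- Pd-catalysed α-arylation of 1-methoxy-2-methyl-1-(trimethylsilyloxy)prop-1-ene with F2 (Pd(dba)2, P(t-Bu)3, ZnF2, DMF, 80 °C), a coupling that tolerates enolisable ketones, gives methyl 2-(4-acetyl-3,5-dimethoxyphenyl)-2-methylpropanoate F3.
- Saponification (LiOH, aq. MeOH, 60 °C) gives 2-(4-acetyl-3,5-dimethoxyphenyl)-2-methylpropanoic acid F4.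
- Activation with 1,1'-carbonyldiimidazole gives 1-{4-[1-(1H-imidazol-1-yl)-2-methyl-1-oxopropan-2-yl]-2,6-dimethoxyphenyl}ethan-1-one F5.
- Decarboxylative C-acylation of Mg(O2CCH2CO2Et)2 with this acyl imidazole gives ethyl 4-(4-acetyl-3,5-dimethoxyphenyl)-4-methyl-3-oxopentanoate F6.
- Cyclisation in P2O5/MeSO3H (50 °C) onto the ring position ortho to the quaternary carbon, which is ortho and para to the two methoxy groups, gives 12.

Step 1. The hindered, tetrasubstituted ketene acetal may react with the aryne by an ene reaction at its allylic methyl hydrogens, or amide may add to the aryne first, in place of the stepwise [2+2] closure. The fallback sets out from 1 and rejoins at 4; the four-membered ring is closed by Pd-catalysed acylation instead of an aryne cycloaddition.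
- α-Arylation of 2-methylpropanal with 1 (Pd(OAc)2, rac-BINAP, Cs2CO3, dioxane, 80 °C) gives 2-(3,5-dimethoxyphenyl)-2-methylpropanal F7.
- NBS (MeCN, 0 °C) should brominate para to one methoxy group and ortho to the side chain to give 2-(2-bromo-3,5-dimethoxyphenyl)-2-methylpropanal F8.
- Intramolecular Pd-catalysed acylation through the aldehyde C–H bond (Pd(OAc)2, rac-BINAP, Cs2CO3, dioxane, 110 °C), a closure known for 2-(2-bromoaryl)-2,2-dialkylacetaldehydes, gives 3,5-dimethoxy-8,8-dimethylbicyclo[4.2.0]octa-1,3,5-trien-7-one F9.
- Ketalisation (HC(OMe)3, MeOH, TsOH cat., rt) returns to 4.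

Step 2. Proton transfer from the acetyl α-hydrogens of 5 to the flanked aryllithium, or slow acyl transfer at this doubly ortho-substituted carbon, may simply return 4. The fallback sets out from 4 and rejoins at 8; the acetyl group is built by carbonyl addition and oxidation instead of acyl substitution.
- The aryllithium 6 is generated as in step 2 and quenched with acetaldehyde (−78 °C) to give racemic 1-(3,5,7,7-tetramethoxy-8,8-dimethylbicyclo[4.2.0]octa-1,3,5-trien-4-yl)ethan-1-ol F10.
- Oxidation with Dess–Martin periodinane (NaHCO3, CH2Cl2, rt) gives the ketal 7.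
- 2 M aq. HCl in THF then gives 8.

**Further compounds**

F1 | step 3 | (4-bromo-2,6-dimethoxyphenyl)lithium | [Li]c1c(OC)cc(Br)cc1OC
F2 | step 3 | 1-(4-bromo-2,6-dimethoxyphenyl)ethan-1-one | CC(=O)c1c(OC)cc(Br)cc1OC
F3 | step 3 | methyl 2-(4-acetyl-3,5-dimethoxyphenyl)-2-methylpropanoate | COC(=O)C(C)(C)c1cc(OC)c(C(C)=O)c(OC)c1
F4 | step 3 | 2-(4-acetyl-3,5-dimethoxyphenyl)-2-methylpropanoic acid | CC(=O)c1c(OC)cc(cc1OC)C(C)(C)C(=O)O
F5 | step 3 | 1-{4-[1-(1H-imidazol-1-yl)-2-methyl-1-oxopropan-2-yl]-2,6-dimethoxyphenyl}ethan-1-one | CC(=O)c1c(OC)cc(cc1OC)C(C)(C)C(=O)n1ccnc1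
F6 | step 3 | ethyl 4-(4-acetyl-3,5-dimethoxyphenyl)-4-methyl-3-oxopentanoate | CCOC(=O)CC(=O)C(C)(C)c1cc(OC)c(C(C)=O)c(OC)c1
F7 | step 1 | 2-(3,5-dimethoxyphenyl)-2-methylpropanal | COc1cc(OC)cc(c1)C(C)(C)C=O
F8 | step 1 | 2-(2-bromo-3,5-dimethoxyphenyl)-2-methylpropanal | COc1cc(OC)c(Br)c(c1)C(C)(C)C=O
F9 | step 1 | 3,5-dimethoxy-8,8-dimethylbicyclo[4.2.0]octa-1,3,5-trien-7-one | COc1cc(OC)c2c(c1)C(C)(C)C2=O
F10 | step 2 | 1-(3,5,7,7-tetramethoxy-8,8-dimethylbicyclo[4.2.0]octa-1,3,5-trien-4-yl)ethan-1-ol (racemic) | CC(O)c1c(OC)cc2c(c1OC)C(OC)(OC)C2(C)C
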